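**Plan**
- Retrosynthesis: open the C12–O6 lactone (C12 back to an allylic alcohol) and the O8 ester, then apply a retro-[3,3] shift that cuts ring bond C3–C4 and re-forms C1–C6. This contracts the ten-membered ring to a cyclohexene-1,2-diol (ring atoms C1, C10, C9, C8, C7, C6) with a vinyl group on C1 and a propargyl-ether alkyne on C6.
- Enabling feature: C1 and C6 are the oxygen-bearing carbons lying 1,6 across the ring. Between them, C2–C3–C4=C5 carries exactly the enone-type unsaturation (towards C6) that an alkynyl oxy-Cope shift leaves behind. The other arc, C10(Me)=C9–C8–C7, closes with C1 and C6 to a six-membered ring that stores the cis 9,10-olefin.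
- Forward: quinone monoketal → cyclohexenone with C7 and C8 → vinyl on C1, alkynyl on C6 → six-to-ten ring enlargement → C6 reduction with C8 acylation → lactone ring → C1 reduction → desilylation.
- Stereochemistry: C7 from Rh/(R)-BINAP conjugate addition; C8 from equatorial hydride delivery next to C7; C6 from 1,3-anti Evans–Tishchenko reduction directed by O8, which also installs the (S)-2-methylbutanoate from (S)-2-methylbutanal; C1 from CBS reduction.
- Olefin geometry: C9=C10 is inherited from the six-membered ring; C4=C5 is set by protonation of the cyclic allenolate from its exocyclic side.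

Key step: step 11

Remark: germacrane numbering (C1–C15) is used throughout. The C1 and C6 carbinol centres of compounds 9–17 are drawn as the expected diastereomers, but both centres are erased in step 11, so either epimer serves. "Ring-cis" at C4=C5 corresponds to 4E by CIP because of the CH2O substituent.

**Route**

Step 1
Reactants: 1 4-methoxy-2-methylphenol
Product: 2 4,4-dimethoxy-2-methylcyclohexa-2,5-dien-1-one
Conditions: PhI(OAc)2, MeOH, 0 °C
Reagents that add atoms: methanol, CO
Why: Hypervalent-iodine oxidative dearomatisation of a p-methoxyphenol in methanol should give the quinone monoketal, whose free carbonyl is C1, whose methyl-bearing olefin is C9=C10 and whose ketal carbon is the future C8.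

Step 2
Reactants: 3 2,3-dibromoprop-1-ene; 4 (4-methoxyphenyl)methanol
Product: 5 1-{[(2-bromoprop-2-en-1-yl)oxy]methyl}-4-methoxybenzene
Conditions: NaH, THF/DMF, 0 °C to rt
Reagents that add atoms: none
Why: Williamson etherification at the allylic bromide, the vinylic bromide being inert to alkoxide.

Step 3
Reactants: 5 1-{[(2-bromoprop-2-en-1-yl)oxy]methyl}-4-methoxybenzene
Product: 6 2-{3-[(4-methoxybenzyl)oxy]prop-1-en-2-yl}-4,4,5,5-tetramethyl-1,3,2-dioxaborolane
Conditions: B2pin2, PdCl2(PPh3)2 (3 mol %), PPh3, KOPh, toluene, 50 °C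
Reagents that add atoms: bis(pinacolato)diboron, CC1(C)OB(OC1(C)C)B1OC(C)(C)C(C)(C)O1
Why: Miyaura borylation of a 1-alkenyl bromide should give the 1,1-disubstituted alkenylboronate that carries C11, C12 (as CH2OPMB) and C13.

Step 4
Reactants: 2 4,4-dimethoxy-2-methylcyclohexa-2,5-dien-1-one; 6 2-{3-[(4-methoxybenzyl)oxy]prop-1-en-2-yl}-4,4,5,5-tetramethyl-1,3,2-dioxaborolane
Product: 7 (5R)-4,4-dimethoxy-5-{3-[(4-methoxybenzyl)oxy]prop-1-en-2-yl}-2-methylcyclohex-2-en-1-one
Conditions: [Rh(OH)((R)-binap)]2 (3 mol % Rh), KOH, dioxane/H2O 10:1, 40 °C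
Reagents that add atoms: none
Why: Rh(I)-catalysed asymmetric conjugate addition of an alkenylboronate (Hayashi–Miyaura type) should go to the unsubstituted enone olefin (β-carbon = C7), because the α-methyl-substituted olefin inserts far more slowly, with the (R)-BINAP ligand, chosen by analogy with its facial sense on cyclohex-2-enones, setting C7.

Step 5
Reactants: 7 (5R)-4,4-dimethoxy-5-{3-[(4-methoxybenzyl)oxy]prop-1-en-2-yl}-2-methylcyclohex-2-en-1-one
Product: 9 6-hydroxy-4,4-dimethoxy-5-{3-[(4-methoxybenzyl)oxy]prop-1-en-2-yl}-2-methylcyclohex-2-en-1-one (6-OH trans to the C5 side chain), via potassium enolate 8 (not isolated)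
Conditions: KHMDS, THF, −78 °C; then 2-(benzenesulfonyl)-3-phenyloxaziridine; aq. NH4Cl
Reagents that add atoms: 2-(benzenesulfonyl)-3-phenyloxaziridine, O=S(=O)(c1ccccc1)N1OC1c1ccccc1
Why: Kinetic deprotonation at C6, the only enolisable α-position, followed by Davis oxaziridine hydroxylation of the enolate should put the oxygen on C6 trans to the C7 side chain (this configuration is inconsequential).

Step 6
Reactants: 9 6-hydroxy-4,4-dimethoxy-5-{3-[(4-methoxybenzyl)oxy]prop-1-en-2-yl}-2-methylcyclohex-2-en-1-one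
Product: 10 1-ethenyl-4,4-dimethoxy-5-{3-[(4-methoxybenzyl)oxy]prop-1-en-2-yl}-2-methylcyclohex-2-ene-1,6-diol (hydroxyls cis)
Conditions: vinylMgBr (3 equiv), CeCl3, THF, −78 to 0 °C
Reagents that add atoms: vinylmagnesium bromide, C=C[Mg]Br
Why: Cerium-mediated 1,2-addition of the vinyl Grignard reagent to the enone carbonyl, activated by chelation with the C6 alkoxide, should give the tertiary bis-allylic alcohol at C1 (its configuration is inconsequential).

Step 7
Reactants: 10 1-ethenyl-4,4-dimethoxy-5-{3-[(4-methoxybenzyl)oxy]prop-1-en-2-yl}-2-methylcyclohex-2-ene-1,6-diol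
Product: 11 2-ethenyl-2-hydroxy-5,5-dimethoxy-6-{3-[(4-methoxybenzyl)oxy]prop-1-en-2-yl}-3-methylcyclohex-3-en-1-one
Conditions: Dess–Martin periodinane, NaHCO3, CH2Cl2, 0 °C
Reagents that add atoms: none
Why: Dess–Martin oxidation should convert the only secondary alcohol into the C6 ketone beside the non-oxidisable tertiary alcohol.

Step 8
Reactants: 11 2-ethenyl-2-hydroxy-5,5-dimethoxy-6-{3-[(4-methoxybenzyl)oxy]prop-1-en-2-yl}-3-methylcyclohex-3-en-1-one; 12 tert-butyldimethyl(prop-2-yn-1-yloxy)silane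
Product: 14 1-ethenyl-6-{3-[(tert-butyldimethylsilyl)oxy]prop-1-yn-1-yl}-4,4-dimethoxy-5-{3-[(4-methoxybenzyl)oxy]prop-1-en-2-yl}-2-methylcyclohex-2-ene-1,6-diol (vinyl and alkynyl trans; alkynyl trans to the C5 side chain), via lithium acetylide 13 (not isolated)
Conditions: 12, n-BuLi, THF, −78 °C; CeCl3; then 11, −78 °C
Reagents that add atoms: none
Why: Addition of the cerium-modified lithium acetylide to the hindered α-alkoxido ketone should occur from the face opposite the C7 side chain, the low basicity of the reagent preventing enolisation towards C7 and loss of methoxide from the C8 ketal.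

Step 9
Reactants: 14 1-ethenyl-6-{3-[(tert-butyldimethylsilyl)oxy]prop-1-yn-1-yl}-4,4-dimethoxy-5-{3-[(4-methoxybenzyl)oxy]prop-1-en-2-yl}-2-methylcyclohex-2-ene-1,6-diol
Product: 15 4-ethenyl-5-{3-[(tert-butyldimethylsilyl)oxy]prop-1-yn-1-yl}-4,5-dihydroxy-6-{3-[(4-methoxybenzyl)oxy]prop-1-en-2-yl}-3-methylcyclohex-2-en-1-one
Conditions: PPTS (cat.), acetone/H2O 10:1, rt
Reagents that add atoms: water, O
Why: Mild acid hydrolysis of the allylic dimethyl ketal through its conjugated oxocarbenium ion should unveil the C8 ketone, aromatisation being impossible now that C1 and C6 are quaternary.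

Step 10
Reactants: 15 4-ethenyl-5-{3-[(tert-butyldimethylsilyl)oxy]prop-1-yn-1-yl}-4,5-dihydroxy-6-{3-[(4-methoxybenzyl)oxy]prop-1-en-2-yl}-3-methylcyclohex-2-en-1-one
Product: 16 1-ethenyl-6-{3-[(tert-butyldimethylsilyl)oxy]prop-1-yn-1-yl}-5-{3-[(4-methoxybenzyl)oxy]prop-1-en-2-yl}-2-methylcyclohex-2-ene-1,4,6-triol (4-OH cis to the C5 side chain)
Conditions: L-Selectride (3.5 equiv), THF, −78 °C; aq. NH4Cl
Reagents that add atoms: none
Why: 1,2-Reduction of the β,β-disubstituted enone by a bulky trialkylborohydride should proceed along the equatorial trajectory (the axial one is blocked by the axial C6 oxygen) and give the axial alcohol cis to the equatorial C7 side chain, which is the C8 configuration of the target.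

Step 11
Reactants: 16 1-ethenyl-6-{3-[(tert-butyldimethylsilyl)oxy]prop-1-yn-1-yl}-5-{3-[(4-methoxybenzyl)oxy]prop-1-en-2-yl}-2-methylcyclohex-2-ene-1,4,6-triol
Product: 19 15-[(tert-butyldimethylsilyl)oxy]-8-hydroxy-12-[(4-methoxybenzyl)oxy]germacra-4,9,11(13)-triene-1,6-dione (ring-cis at C4=C5 and C9=C10; C7 and C8 as in the target), via tripotassium trialkoxide 17 (not isolated), via ring-expanded trianion 18 (not isolated)
Conditions: KH (4 equiv), 18-crown-6, THF, 0 °C to rt; inverse quench into AcOH/THF, −78 °C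
Reagents that add atoms: none
Why: KH converts all three hydroxyls into alkoxides (17); the vicinal C1 and C6 alkoxides both weaken the C1–C6 bond, and the 3,4-dioxido-1-en-5-yne array C3=C2–C1–C6–C5≡C4, with vinyl and alkynyl trans-diequatorial on the cyclohexene half-chair, should undergo a concerted chair-like [3,3] shift that forms C3–C4, breaks C1–C6 and leaves the C1 enolate and the C6 allenolate of 18. The closest known reaction types are the dianionic oxy-Cope ring enlargement of 1,2-dialkenylcycloalkane-1,2-diols to 1,6-diketones and the acetylenic oxy-Cope rearrangement, which gives 2-enones by way of allenolates. The ten-membered ring is closed not by an end-to-end cyclisation but by a four-atom enlargement of the six-membered ring through a six-centre pericyclic transition state, so no medium-ring closure has to be paid for. No stereocentre is created: C7 and C8 are spectators, the carbinol centres C1 and C6 become carbonyl carbons, and the C9=C10 olefin keeps the cis geometry imposed by the six-membered ring. Two selectivities are needed: scission of C1–C6 rather than the competing shift of the C6 alkoxide through the C7 propenyl group (C6–C7 scission), secured because only C1–C6 is flanked by two alkoxides; and the ring-cis C4=C5 geometry, secured because the cyclic allenolate is protonated at C5 in the plane of the C4 substituents from the open CH2OTBS side and not from the ring side, which is also the more stable cyclodec-2-enone geometry. The inverse acidic quench at −78 °C protonates O8 and both enolates before retro-aldol or transannular aldol reactions can start, and the free C8 hydroxyl then masks the C1 ketone as a cyclic hemiketal.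

Step 12
Reactants: 20 (2S)-2-methylbutan-1-ol
Product: 21 (2S)-2-methylbutanal
Conditions: TEMPO (10 mol %), PhI(OAc)2, CH2Cl2, 0 °C; used as a solution
Reagents that add atoms: none
Why: Oxoammonium-mediated oxidation of the primary alcohol under non-basic conditions should leave the α-stereocentre untouched.

Step 13
Reactants: 19 15-[(tert-butyldimethylsilyl)oxy]-8-hydroxy-12-[(4-methoxybenzyl)oxy]germacra-4,9,11(13)-triene-1,6-dione; 21 (2S)-2-methylbutanal
Product: 22 15-[(tert-butyldimethylsilyl)oxy]-6-hydroxy-12-[(4-methoxybenzyl)oxy]-8-[(2S)-2-methylbutanoyloxy]germacra-4,9,11(13)-trien-1-one (C6, C7, C8 as in the target)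
Conditions: SmI2 (30 mol %), 21 (6 equiv), THF, −10 °C
Reagents that add atoms: none
Why: In the Evans–Tishchenko reduction the samarium-bound hemiacetal formed at O8 should deliver its hydride intramolecularly to the C6 ketone through a six-membered transition state, giving the 1,3-anti C6 alcohol and at the same time turning the aldehyde into the O8 (S)-2-methylbutanoate, while C1 remains masked as the O8/C1 hemiketal until O8 is acylated.

Step 14
Reactants: 22 15-[(tert-butyldimethylsilyl)oxy]-6-hydroxy-12-[(4-methoxybenzyl)oxy]-8-[(2S)-2-methylbutanoyloxy]germacra-4,9,11(13)-trien-1-one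
Product: 23 15-[(tert-butyldimethylsilyl)oxy]-6,12-dihydroxy-8-[(2S)-2-methylbutanoyloxy]germacra-4,9,11(13)-trien-1-one
Conditions: DDQ, CH2Cl2/pH 7 buffer 10:1, 0 °C
Reagents that add atoms: none
Why: Oxidative cleavage of the p-methoxybenzyl ether by DDQ should free the C12 allylic alcohol without touching the silyl ether or the ester.

Step 15
Reactants: 23 15-[(tert-butyldimethylsilyl)oxy]-6,12-dihydroxy-8-[(2S)-2-methylbutanoyloxy]germacra-4,9,11(13)-trien-1-one
Product: 25 15-[(tert-butyldimethylsilyl)oxy]-8-[(2S)-2-methylbutanoyloxy]-1-oxogermacra-4,9,11(13)-trien-12,6-olide, via lactol 24 (not isolated)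
Conditions: TEMPO (20 mol %), PhI(OAc)2 (2.5 equiv), CH2Cl2, rt
Reagents that add atoms: none
Why: Primary-selective TEMPO/PhI(OAc)2 oxidation should give the 2-substituted acrolein, which is trapped by the C6 hydroxyl as a lactol and oxidised on to the α-methylene-γ-butyrolactone, the trans ring fusion following from the C6 and C7 configurations already set.

Step 16
Reactants: 25 15-[(tert-butyldimethylsilyl)oxy]-8-[(2S)-2-methylbutanoyloxy]-1-oxogermacra-4,9,11(13)-trien-12,6-olide
Product: 26 15-[(tert-butyldimethylsilyl)oxy]-1-hydroxy-8-[(2S)-2-methylbutanoyloxy]germacra-4,9,11(13)-trien-12,6-olide (1S)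
Conditions: (R)-2-methyl-CBS-oxazaborolidine (0.5 equiv), catecholborane, toluene, −78 °C
Reagents that add atoms: none
Why: In the Corey–Bakshi–Shibata reduction of the α-methyl enone the alkenyl flank (C10) should act as the large group and C2H2 as the small one, so that the (R)-catalyst gives the (1S)-allylic alcohol under reagent control, while catecholborane at −78 °C spares lactone and ester.

Step 17
Reactants: 26 15-[(tert-butyldimethylsilyl)oxy]-1-hydroxy-8-[(2S)-2-methylbutanoyloxy]germacra-4,9,11(13)-trien-12,6-olide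
Product: 27 CNP0526758.1, (1S,6R,7R,8R)-1,15-dihydroxy-8-[(2S)-2-methylbutanoyloxy]germacra-4,9,11(13)-trien-12,6-olide (4E,9Z; both ring olefins cis in the ring)
Conditions: HF·pyridine, pyridine/THF, 0 °C
Reagents that add atoms: none
Why: Buffered fluoride cleavage of the primary allylic silyl ether should leave the α-methylene lactone, the ester and both olefin geometries untouched.

**Compound list**

1 | 4-methoxy-2-methylphenol | COc1ccc(O)c(C)c1 | starting material
2 | 4,4-dimethoxy-2-methylcyclohexa-2,5-dien-1-one | COC1(OC)C=CC(=O)C(C)=C1 | intermediate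
3 | 2,3-dibromoprop-1-ene | C=C(Br)CBr | starting material
4 | (4-methoxyphenyl)methanol | COc1ccc(CO)cc1 | starting material
5 | 1-{[(2-bromoprop-2-en-1-yl)oxy]methyl}-4-methoxybenzene | C=C(Br)COCc1ccc(OC)cc1 | intermediate
6 | 2-{3-[(4-methoxybenzyl)oxy]prop-1-en-2-yl}-4,4,5,5-tetramethyl-1,3,2-dioxaborolane | C=C(COCc1ccc(OC)cc1)B1OC(C)(C)C(C)(C)O1 | intermediate
7 | (5R)-4,4-dimethoxy-5-{3-[(4-methoxybenzyl)oxy]prop-1-en-2-yl}-2-methylcyclohex-2-en-1-one | O=C1C[C@H](C(=C)COCc2ccc(OC)cc2)C(OC)(OC)C=C1C | intermediate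
8 | potassium enolate of 7 (O1–C1=C6) | [O-]C1=C[C@H](C(=C)COCc2ccc(OC)cc2)C(OC)(OC)C=C1C.[K+] | intermediate (not isolated)
9 | 6-hydroxy-4,4-dimethoxy-5-{3-[(4-methoxybenzyl)oxy]prop-1-en-2-yl}-2-methylcyclohex-2-en-1-one, 6-OH trans to the C5 side chain | O=C1[C@@H](O)[C@H](C(=C)COCc2ccc(OC)cc2)C(OC)(OC)C=C1C | intermediate
10 | 1-ethenyl-4,4-dimethoxy-5-{3-[(4-methoxybenzyl)oxy]prop-1-en-2-yl}-2-methylcyclohex-2-ene-1,6-diol, hydroxyls cis | C=C[C@]1(O)[C@@H](O)[C@H](C(=C)COCc2ccc(OC)cc2)C(OC)(OC)C=C1C | intermediate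
11 | 2-ethenyl-2-hydroxy-5,5-dimethoxy-6-{3-[(4-methoxybenzyl)oxy]prop-1-en-2-yl}-3-methylcyclohex-3-en-1-one | C=C[C@]1(O)C(=O)[C@H](C(=C)COCc2ccc(OC)cc2)C(OC)(OC)C=C1C | intermediate
12 | tert-butyldimethyl(prop-2-yn-1-yloxy)silane | C#CCO[Si](C)(C)C(C)(C)C | starting material
13 | lithium acetylide of 12 | [Li+].[C-]#CCO[Si](C)(C)C(C)(C)C | intermediate (not isolated)
14 | 1-ethenyl-6-{3-[(tert-butyldimethylsilyl)oxy]prop-1-yn-1-yl}-4,4-dimethoxy-5-{3-[(4-methoxybenzyl)oxy]prop-1-en-2-yl}-2-methylcyclohex-2-ene-1,6-diol, vinyl and alkynyl trans | C=C[C@]1(O)[C@@](O)(C#CCO[Si](C)(C)C(C)(C)C)[C@H](C(=C)COCc2ccc(OC)cc2)C(OC)(OC)C=C1C | intermediate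
15 | 4-ethenyl-5-{3-[(tert-butyldimethylsilyl)oxy]prop-1-yn-1-yl}-4,5-dihydroxy-6-{3-[(4-methoxybenzyl)oxy]prop-1-en-2-yl}-3-methylcyclohex-2-en-1-one | C=C[C@]1(O)[C@@](O)(C#CCO[Si](C)(C)C(C)(C)C)[C@H](C(=C)COCc2ccc(OC)cc2)C(=O)C=C1C | intermediate
16 | 1-ethenyl-6-{3-[(tert-butyldimethylsilyl)oxy]prop-1-yn-1-yl}-5-{3-[(4-methoxybenzyl)oxy]prop-1-en-2-yl}-2-methylcyclohex-2-ene-1,4,6-triol, 4-OH cis to the C5 side chain | C=C[C@]1(O)[C@@](O)(C#CCO[Si](C)(C)C(C)(C)C)[C@H](C(=C)COCc2ccc(OC)cc2)[C@H](O)C=C1C | intermediate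
17 | tripotassium trialkoxide of 16 | C=C[C@]1([O-])[C@@]([O-])(C#CCO[Si](C)(C)C(C)(C)C)[C@H](C(=C)COCc2ccc(OC)cc2)[C@H]([O-])C=C1C.[K+].[K+].[K+] | intermediate (not isolated)
18 | tripotassium salt of the ten-membered C1 enolate, C6 allenolate and C8 alkoxide (enolate geometry and allene helicity not fixed) | [O-]C1=CCC(CO[Si](C)(C)C(C)(C)C)=C=C([O-])[C@H](C(=C)COCc2ccc(OC)cc2)[C@H]([O-])/C=C1/C.[K+].[K+].[K+] | intermediate (not isolated)
19 | 15-[(tert-butyldimethylsilyl)oxy]-8-hydroxy-12-[(4-methoxybenzyl)oxy]germacra-4,9,11(13)-triene-1,6-dione, ring-cis at C4=C5 and C9=C10 | O=C1CC/C(CO[Si](C)(C)C(C)(C)C)=C\C(=O)[C@H](C(=C)COCc2ccc(OC)cc2)[C@H](O)/C=C1/C | intermediate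
20 | (2S)-2-methylbutan-1-ol | CC[C@H](C)CO | starting material
21 | (2S)-2-methylbutanal | CC[C@H](C)C=O | intermediate
22 | 15-[(tert-butyldimethylsilyl)oxy]-6-hydroxy-12-[(4-methoxybenzyl)oxy]-8-[(2S)-2-methylbutanoyloxy]germacra-4,9,11(13)-trien-1-one | O=C1CC/C(CO[Si](C)(C)C(C)(C)C)=C\[C@@H](O)[C@H](C(=C)COCc2ccc(OC)cc2)[C@H](OC(=O)[C@@H](C)CC)/C=C1/C | intermediate
23 | 15-[(tert-butyldimethylsilyl)oxy]-6,12-dihydroxy-8-[(2S)-2-methylbutanoyloxy]germacra-4,9,11(13)-trien-1-one | O=C1CC/C(CO[Si](C)(C)C(C)(C)C)=C\[C@@H](O)[C@H](C(=C)CO)[C@H](OC(=O)[C@@H](C)CC)/C=C1/C | intermediate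
24 | 12-hydroxy-12,6-lactol of 23 (anomeric mixture) | O=C1CC/C(CO[Si](C)(C)C(C)(C)C)=C\[C@H]2OC(O)C(=C)[C@@H]2[C@H](OC(=O)[C@@H](C)CC)/C=C1/C | intermediate (not isolated)
25 | 15-[(tert-butyldimethylsilyl)oxy]-8-[(2S)-2-methylbutanoyloxy]-1-oxogermacra-4,9,11(13)-trien-12,6-olide | O=C1CC/C(CO[Si](C)(C)C(C)(C)C)=C\[C@H]2OC(=O)C(=C)[C@@H]2[C@H](OC(=O)[C@@H](C)CC)/C=C1/C | intermediate
26 | (1S)-15-[(tert-butyldimethylsilyl)oxy]-1-hydroxy-8-[(2S)-2-methylbutanoyloxy]germacra-4,9,11(13)-trien-12,6-olide | O[C@H]1CC/C(CO[Si](C)(C)C(C)(C)C)=C\[C@H]2OC(=O)C(=C)[C@@H]2[C@H](OC(=O)[C@@H](C)CC)/C=C1/C | intermediate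
27 | CNP0526758.1, (1S,6R,7R,8R)-1,15-dihydroxy-8-[(2S)-2-methylbutanoyloxy]germacra-4,9,11(13)-trien-12,6-olide | C=C1C(=O)O[C@@H]2/C=C(/CO)CC[C@H](O)/C(C)=C\[C@@H](OC(=O)[C@@H](C)CC)[C@@H]12 | target

**Step count and risks**

Total step count: 17. Longest linear sequence: 15 steps (from 3 and 4 to 27 through steps 2–11 and 13–17).

Steps most likely to fail:

1. Step 11 (ring enlargement). Possible failure modes are a competing [3,3] shift of the C6 alkoxide through the C7 propenyl group with C6–C7 scission, loss of the acetylide by retro-addition from the potassium alkoxide, or protonation of the allenolate from the ring side giving the ring-trans enone. The fallback stores the 4,5-olefin in a second six-membered ring and opens C1–C6 by glycol cleavage instead of a sigmatropic shift. It sets out from 10. 2-Bromoprop-2-en-1-ol is silylated (TBSCl, imidazole) to [(2-bromoprop-2-en-1-yl)oxy](tert-butyl)dimethylsilane F1. The monosubstituted vinyl group of 10 is hydroborated with 9-BBN, used in only slight excess over what the two hydroxyls consume so that the 1,1-disubstituted C11=C13 allylic-ether olefin next to the ketal carbon should remain, to give the B-alkyl borane F2. F2 is coupled directly with F1 (Pd(dppf)Cl2, K3PO4, DMF/THF/H2O; B-alkyl Suzuki coupling) to the C1 side-chain diol F3. Dess–Martin oxidation gives the C6 ketone F4, vinylmagnesium bromide/CeCl3 the divinyl-type diol F5, PPTS in wet acetone the C8 enone F6, and L-Selectride the triol F7. Ring-closing metathesis (Hoveyda–Grubbs II, toluene, 80 °C) closes the cyclohexene that holds C4=C5, giving the hexahydronaphthalene-4a,8a-diol F8. Pb(OAc)4 cleavage of its ring-fusion glycol returns to the route at 19.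

2. Step 13 (Evans–Tishchenko). Possible failure modes are hydride delivery to C1 instead of C6, slow turnover because O8 is held in the hemiketal, acyl migration, or epimerisation of the aldehyde. The fallback separates acylation from reduction and puts both carbinol centres under reagent control. It sets out from 19. Esterification of O8 with (S)-2-methylbutanoic acid (DIC, DMAP) gives the 8-O-acyl dione F9. Reduction of both enone carbonyls with (R)-2-methyl-CBS-oxazaborolidine and catecholborane, the alkenyl flank acting as the large group at C1 and at C6, gives the 1,6-diol F10. DDQ removes the p-methoxybenzyl group to give the triol F11, and primary-selective TEMPO/PhI(OAc)2 lactonisation returns to the route at 26.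

3. Step 10 (C8 reduction). Possible failure modes are poor facial selectivity of hydride delivery next to two quaternary carbinol carbons, or retro-aldol opening of the β-hydroxy ketone by the basic hydride. The fallback accepts the equatorial alcohol and corrects C8 by substitution with inversion. It sets out from 15. Luche reduction (NaBH4, CeCl3, MeOH, −78 °C) gives the C8 epimer of the triol, F12. Mitsunobu reaction of its only secondary alcohol with 4-nitrobenzoic acid (PPh3, DIAD) gives the inverted 4-nitrobenzoate F13, and methanolysis (K2CO3, MeOH) returns to the route at 16.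

Further compounds
F1 | step 11 | [(2-bromoprop-2-en-1-yl)oxy](tert-butyl)dimethylsilane | C=C(Br)CO[Si](C)(C)C(C)(C)C
F2 | step 11 | B-alkyl-9-borabicyclo[3.3.1]nonane from hydroboration of the vinyl group of 10 | B1(CC[C@]2(O)[C@@H](O)[C@H](C(=C)COCc3ccc(OC)cc3)C(OC)(OC)C=C2C)C2CCCC1CCC2
F3 | step 11 | 1-[3-({[tert-butyl(dimethyl)silyl]oxy}methyl)but-3-en-1-yl]-4,4-dimethoxy-5-{3-[(4-methoxybenzyl)oxy]prop-1-en-2-yl}-2-methylcyclohex-2-ene-1,6-diol | C=C(CO[Si](C)(C)C(C)(C)C)CC[C@]1(O)[C@@H](O)[C@H](C(=C)COCc2ccc(OC)cc2)C(OC)(OC)C=C1C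
F4 | step 11 | 6-ketone of F3 (α-hydroxy ketone) | C=C(CO[Si](C)(C)C(C)(C)C)CC[C@]1(O)C(=O)[C@H](C(=C)COCc2ccc(OC)cc2)C(OC)(OC)C=C1C
F5 | step 11 | 6-ethenyl-1,6-diol from vinyl addition to F4 | C=C(CO[Si](C)(C)C(C)(C)C)CC[C@]1(O)[C@@](O)(C=C)[C@H](C(=C)COCc2ccc(OC)cc2)C(OC)(OC)C=C1C
F6 | step 11 | C8 enone from ketal hydrolysis of F5 | C=C(CO[Si](C)(C)C(C)(C)C)CC[C@]1(O)[C@@](O)(C=C)[C@H](C(=C)COCc2ccc(OC)cc2)C(=O)C=C1C
F7 | step 11 | 1,4,6-triol from reduction of F6 (4-OH cis to the C5 side chain) | C=C(CO[Si](C)(C)C(C)(C)C)CC[C@]1(O)[C@@](O)(C=C)[C@H](C(=C)COCc2ccc(OC)cc2)[C@H](O)C=C1C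
F8 | step 11 | hexahydronaphthalene-4a,8a-diol from ring-closing metathesis of F7 (ring fusion C1–C6; olefins C4=C5 and C9=C10 each in a six-membered ring) | CC1=C[C@@H](O)[C@@H](C(=C)COCc2ccc(OC)cc2)[C@]2(O)C=C(CO[Si](C)(C)C(C)(C)C)CC[C@@]12O
F9 | step 13 | 15-[(tert-butyldimethylsilyl)oxy]-12-[(4-methoxybenzyl)oxy]-8-[(2S)-2-methylbutanoyloxy]germacra-4,9,11(13)-triene-1,6-dione | O=C1CC/C(CO[Si](C)(C)C(C)(C)C)=C\C(=O)[C@H](C(=C)COCc2ccc(OC)cc2)[C@H](OC(=O)[C@@H](C)CC)/C=C1/C
F10 | step 13 | 1,6-diol from double CBS reduction of F9 | O[C@H]1CC/C(CO[Si](C)(C)C(C)(C)C)=C\[C@@H](O)[C@H](C(=C)COCc2ccc(OC)cc2)[C@H](OC(=O)[C@@H](C)CC)/C=C1/C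
F11 | step 13 | 1,6,12-triol from PMB removal of F10 | O[C@H]1CC/C(CO[Si](C)(C)C(C)(C)C)=C\[C@@H](O)[C@H](C(=C)CO)[C@H](OC(=O)[C@@H](C)CC)/C=C1/C
F12 | step 10 | C8 (ring C4) epimer of 16 | C=C[C@]1(O)[C@@](O)(C#CCO[Si](C)(C)C(C)(C)C)[C@H](C(=C)COCc2ccc(OC)cc2)[C@@H](O)C=C1C
F13 | step 10 | 4-nitrobenzoate of 16 at the C8 (ring C4) oxygen | C=C[C@]1(O)[C@@](O)(C#CCO[Si](C)(C)C(C)(C)C)[C@H](C(=C)COCc2ccc(OC)cc2)[C@H](OC(=O)c2ccc(cc2)[N+](=O)[O-])C=C1C
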